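In ring D the ether carbons C1 (bonded to the ring C oxygen) and C5 (bonded to the ring E oxygen) are meta to each other. The hydroxyl carbon C4 is para to C1 and ortho to C5, so a formyl group at C4 activates both carbons for SNAr and is later exchanged for that hydroxyl.
The last disconnections are the seventeen O-benzyl groups (hydrogenolysis) and the C4 hydroxyl of ring D (formyl-to-hydroxyl oxidation). The key disconnection then cuts both aryl C–O bonds of ring D, giving 2-(benzyloxy)-4,6-difluorobenzaldehyde, the A–B–C trimer phenol and the E–F–G trimer phenol.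
A–B–C: the ring A phenol takes the para fluorine of a second portion of the same difluoroaldehyde, which becomes ring B. Benzyl oxide takes the ortho fluorine and CHO becomes OH; copper-catalysed coupling with a ring C ortho-bromoaldehyde follows, and again CHO becomes OH.
E–F–G: the ring G phenol is coupled with a ring F para-bromoaldehyde and CHO becomes OH; coupling with a ring E ortho-bromoaldehyde follows, and again CHO becomes OH.
No ring is built, since all seven benzene rings are bought. They are joined in the order A–B, B–C and G–F, F–E (two parallel branches), then C–D and D–E in one pot.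

Key step: step 22

Assumption: the target has no stereocentre and no isolable axis, so nothing stereochemical has to be controlled. Rings are lettered A to G from the 2,4,6-trihydroxyphenyl end.
Remark: all formyl-to-hydroxyl steps act on fully etherified aldehydes, on which alkaline H2O2 is ineffective. The peracid (Baeyer–Villiger) form of the Dakin oxidation is therefore used, and the aryl formate is cleaved by methanolysis.
Remark: rings C and E carry a benzyloxy group para to the carbon to be etherified, which weakens SNAr activation. These rings, and ring F, therefore enter as bromoaldehydes under copper catalysis.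

Step 1
Reactants: 1 3,5-difluorophenol
Product: 2 2,4-difluoro-6-hydroxybenzaldehyde
Conditions: MgCl2, Et3N, (CH2O)n, MeCN, reflux; aq. HCl work-up
Reagents that add atoms: paraformaldehyde (reacts as formaldehyde), C=O
Why: Casnati–Skattebøl ortho-formylation: the magnesium phenoxide hands formaldehyde only to a carbon next to the phenol oxygen, both such carbons are equivalent, and the formyl group therefore ends between O and F rather than between the two fluorines, where metalation of the benzyl ether would have placed it.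

Step 2
Reactants: 2 2,4-difluoro-6-hydroxybenzaldehyde
Product: 3 2-(benzyloxy)-4,6-difluorobenzaldehyde
Conditions: BnBr, K2CO3, DMF, rt
Reagents that add atoms: benzyl bromide, BrCc1ccccc1
Why: Williamson ether synthesis: at room temperature the weakly nucleophilic, chelated phenoxide is benzylated much faster than it could attack a C–F bond of a second molecule.

Step 3
Reactants: 4 2,4,6-trihydroxybenzaldehyde
Product: 5 2,4,6-tris(benzyloxy)benzaldehyde
Conditions: BnBr (excess), K2CO3, DMF, 60 °C, argon
Reagents that add atoms: benzyl bromide, BrCc1ccccc1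
Why: Threefold Williamson ether synthesis: the formyl group lowers the carbon nucleophilicity of the phloroglucinol ring, so O-benzylation should prevail over C-benzylation, and heating with excess bromide brings in the two chelated ortho hydroxyls.

Step 4
Reactants: 5 2,4,6-tris(benzyloxy)benzaldehyde
Product: 7 2,4,6-tris(benzyloxy)phenol, via ring A formate 6 (not isolated)
Conditions: mCPBA, CH2Cl2, 0 °C → rt; then cat. K2CO3, MeOH–THF, rt
Reagents that add atoms: mCPBA, O=C(OO)c1cccc(Cl)c1
Why: Baeyer–Villiger form of the Dakin oxidation: the aryl group, enriched by two ortho and one para benzyloxy groups, migrates in preference to hydrogen, and the labile aryl formate is removed by base-catalysed methanolysis that leaves benzyl ethers alone.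

Step 5
Reactants: 7 2,4,6-tris(benzyloxy)phenol; 3 2-(benzyloxy)-4,6-difluorobenzaldehyde
Product: 8 2-(benzyloxy)-6-fluoro-4-[2,4,6-tris(benzyloxy)phenoxy]benzaldehyde
Conditions: Cs2CO3, NMP, 50 °C, argon
Reagents that add atoms: none
Why: Nucleophilic aromatic substitution (SNAr) by addition–elimination: the di-ortho-substituted phenoxide should take the fluorine para to the formyl group, which lies between two hydrogens, and leave the fluorine beside the formyl group, so that this step is also a small-scale test of the selectivity needed in step 22.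

Step 6
Reactants: 8 2-(benzyloxy)-6-fluoro-4-[2,4,6-tris(benzyloxy)phenoxy]benzaldehyde
Product: 9 2,6-bis(benzyloxy)-4-[2,4,6-tris(benzyloxy)phenoxy]benzaldehyde
Conditions: BnOH, NaH, THF–DMF, 0 → 50 °C
Reagents that add atoms: benzyl alcohol, OCc1ccccc1
Why: SNAr with sodium benzyl oxide: the remaining fluorine is ortho to the formyl group and is a far better leaving group than the electron-rich aryloxide at the para carbon, so only the C–F bond is exchanged and ring B receives its second benzyloxy group.

Step 7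
Reactants: 9 2,6-bis(benzyloxy)-4-[2,4,6-tris(benzyloxy)phenoxy]benzaldehyde
Product: 11 2,6-bis(benzyloxy)-4-[2,4,6-tris(benzyloxy)phenoxy]phenol, via A–B formate 10 (not isolated)
Conditions: mCPBA, CH2Cl2, 0 °C → rt; then cat. K2CO3, MeOH–THF, rt
Reagents that add atoms: mCPBA, O=C(OO)c1cccc(Cl)c1
Why: Baeyer–Villiger form of the Dakin oxidation followed by formate methanolysis: the 2,6-dialkoxy-4-aryloxyphenyl group has a high migratory aptitude, and a slight excess of peracid at low temperature should spare the electron-rich ring A.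

Step 8
Reactants: 12 5-bromo-1,2,3-trimethoxybenzene
Product: 13 6-bromo-2,3,4-trimethoxybenzaldehyde
Conditions: Cl2CHOMe, TiCl4, CH2Cl2, 0 °C; then H2O
Reagents that add atoms: dichloromethyl methyl ether, COC(Cl)Cl; water, O
Why: Rieche formylation, an electrophilic aromatic substitution: the two free ring positions are equivalent and each is para to one and ortho to another methoxy group, so a single aldehyde should form, and any loss of the methyl group next to the new carbonyl is harmless because step 9 removes all three.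

Step 9
Reactants: 13 6-bromo-2,3,4-trimethoxybenzaldehyde
Product: 14 6-bromo-2,3,4-trihydroxybenzaldehyde
Conditions: BBr3, CH2Cl2, −78 °C → rt; then H2O
Reagents that add atoms: none
Why: Lewis-acid ether cleavage with BBr3: each aryl methyl ether is opened by bromide attack on the methyl carbon of the boron complex, while the aryl bromide and the aldehyde are recovered unchanged after hydrolysis.

Step 10
Reactants: 14 6-bromo-2,3,4-trihydroxybenzaldehyde
Product: 15 2,3,4-tris(benzyloxy)-6-bromobenzaldehyde
Conditions: BnBr (excess), K2CO3, DMF, 60 °C, argon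
Reagents that add atoms: benzyl bromide, BrCc1ccccc1
Why: Threefold Williamson ether synthesis under argon, as is routine for pyrogallol aldehydes; the aryl bromide is inert to carbonate and the phenoxides are alkylated before air oxidation can set in.

Step 11
Reactants: 11 2,6-bis(benzyloxy)-4-[2,4,6-tris(benzyloxy)phenoxy]phenol; 15 2,3,4-tris(benzyloxy)-6-bromobenzaldehyde
Product: 16 2,3,4-tris(benzyloxy)-6-{2,6-bis(benzyloxy)-4-[2,4,6-tris(benzyloxy)phenoxy]phenoxy}benzaldehyde
Conditions: CuI (20 mol %), picolinic acid (40 mol %), K3PO4, DMSO, 95 °C, argon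
Reagents that add atoms: none
Why: Ullmann-type diaryl ether synthesis: the bromine lies ortho to the formyl group, which speeds its reaction with copper, and has a hydrogen on its other side, while the picolinate-ligated copper catalyst is of the kind used for di-ortho-substituted phenols.

Step 12
Reactants: 16 2,3,4-tris(benzyloxy)-6-{2,6-bis(benzyloxy)-4-[2,4,6-tris(benzyloxy)phenoxy]phenoxy}benzaldehyde
Product: 18 A–B–C trimer phenol 2,3,4-tris(benzyloxy)-6-{2,6-bis(benzyloxy)-4-[2,4,6-tris(benzyloxy)phenoxy]phenoxy}phenol, via A–B–C formate 17 (not isolated)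
Conditions: mCPBA, CH2Cl2, 0 °C → rt; then cat. K2CO3, MeOH–THF, rt
Reagents that add atoms: mCPBA, O=C(OO)c1cccc(Cl)c1
Why: Baeyer–Villiger form of the Dakin oxidation followed by formate methanolysis: the migrating ring C carbon has an aryloxy and a benzyloxy group ortho and a benzyloxy group para, so aryl migration should be fast and unveil the ring C hydroxyl beside the ring B ether.

Step 13
Reactants: 19 3,4,5-trihydroxybenzaldehyde
Product: 20 3,4,5-tris(benzyloxy)benzaldehyde
Conditions: BnBr (excess), K2CO3, DMF, 50 °C, argon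
Reagents that add atoms: benzyl bromide, BrCc1ccccc1
Why: Threefold Williamson ether synthesis of a gallic-type triol, run under argon because the free pyrogallol unit is air-sensitive in base.

Step 14
Reactants: 20 3,4,5-tris(benzyloxy)benzaldehyde
Product: 22 3,4,5-tris(benzyloxy)phenol, via ring G formate 21 (not isolated)
Conditions: mCPBA, CH2Cl2, rt → reflux; then cat. K2CO3, MeOH–THF, rt
Reagents that add atoms: mCPBA, O=C(OO)c1cccc(Cl)c1
Why: Baeyer–Villiger form of the Dakin oxidation followed by formate methanolysis: the para benzyloxy group gives the aryl group enough migratory aptitude, as is well established for 3,4,5-trialkoxybenzaldehydes.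

Step 15
Reactants: 20 3,4,5-tris(benzyloxy)benzaldehyde
Product: 23 3,4,5-tris(benzyloxy)-2-bromobenzaldehyde
Conditions: NBS, MeCN, 0 °C → rt, dark
Reagents that add atoms: N-bromosuccinimide, O=C1CCC(=O)N1Br
Why: Electrophilic aromatic bromination: the two free positions of the aldehyde are equivalent and each is ortho and para to benzyloxy groups, the first bromine deactivates the ring against a second one, and a polar solvent in the dark suppresses radical attack at the benzylic CH2 groups.

Step 16
Reactants: 24 4-bromo-3,5-dimethoxybenzaldehyde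
Product: 25 4-bromo-3,5-dihydroxybenzaldehyde
Conditions: BBr3, CH2Cl2, −78 °C → rt; then H2O
Reagents that add atoms: none
Why: Lewis-acid ether cleavage with BBr3 removes both methyl groups by bromide attack at the methyl carbon and leaves the aryl bromide and the aldehyde in place.

Step 17
Reactants: 25 4-bromo-3,5-dihydroxybenzaldehyde
Product: 26 3,5-bis(benzyloxy)-4-bromobenzaldehyde
Conditions: BnBr, K2CO3, DMF, 50 °C
Reagents that add atoms: benzyl bromide, BrCc1ccccc1
Why: Twofold Williamson ether synthesis on two equivalent, unchelated phenols, with no competing reaction of the aryl bromide.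

Step 18
Reactants: 22 3,4,5-tris(benzyloxy)phenol; 26 3,5-bis(benzyloxy)-4-bromobenzaldehyde
Product: 27 3,5-bis(benzyloxy)-4-[3,4,5-tris(benzyloxy)phenoxy]benzaldehyde
Conditions: CuI (20 mol %), picolinic acid (40 mol %), K3PO4, DMSO, 105 °C, argon
Reagents that add atoms: none
Why: Ullmann-type diaryl ether synthesis between an unhindered, electron-rich phenol and a bromide activated by the para formyl group; the two flanking benzyloxy groups slow the coupling, but 2,6-dialkoxyaryl bromides lie within the classical scope of copper-mediated phenoxide arylation.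

Step 19
Reactants: 27 3,5-bis(benzyloxy)-4-[3,4,5-tris(benzyloxy)phenoxy]benzaldehyde
Product: 29 3,5-bis(benzyloxy)-4-[3,4,5-tris(benzyloxy)phenoxy]phenol, via F–G formate 28 (not isolated)
Conditions: mCPBA, CH2Cl2, rt → reflux; then cat. K2CO3, MeOH–THF, rt
Reagents that add atoms: mCPBA, O=C(OO)c1cccc(Cl)c1
Why: Baeyer–Villiger form of the Dakin oxidation followed by formate methanolysis: conversion of 4-aryloxybenzaldehydes into 4-aryloxyphenols by peracid is a standard sequence, the para aryloxy oxygen supporting aryl migration.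

Step 20
Reactants: 29 3,5-bis(benzyloxy)-4-[3,4,5-tris(benzyloxy)phenoxy]phenol; 23 3,4,5-tris(benzyloxy)-2-bromobenzaldehyde
Product: 30 3,4,5-tris(benzyloxy)-2-{3,5-bis(benzyloxy)-4-[3,4,5-tris(benzyloxy)phenoxy]phenoxy}benzaldehyde
Conditions: CuI (20 mol %), picolinic acid (40 mol %), K3PO4, DMSO, 95 °C, argon
Reagents that add atoms: none
Why: Ullmann-type diaryl ether synthesis: the phenol oxygen has hydrogens on both sides and the bromide is activated by the ortho formyl group, the combination long used to make ethers of 2-bromo-3,4,5-trialkoxybenzoyl units.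

Step 21
Reactants: 30 3,4,5-tris(benzyloxy)-2-{3,5-bis(benzyloxy)-4-[3,4,5-tris(benzyloxy)phenoxy]phenoxy}benzaldehyde
Product: 32 E–F–G trimer phenol 3,4,5-tris(benzyloxy)-2-{3,5-bis(benzyloxy)-4-[3,4,5-tris(benzyloxy)phenoxy]phenoxy}phenol, via E–F–G formate 31 (not isolated)
Conditions: mCPBA, CH2Cl2, 0 °C → rt; then cat. K2CO3, MeOH–THF, rt
Reagents that add atoms: mCPBA, O=C(OO)c1cccc(Cl)c1
Why: Baeyer–Villiger form of the Dakin oxidation followed by formate methanolysis: an ortho aryloxy and a para benzyloxy group drive aryl migration and give the ring E hydroxyl next to the ring F ether on one side and a hydrogen on the other.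

Step 22
Reactants: 3 2-(benzyloxy)-4,6-difluorobenzaldehyde; 18 A–B–C trimer phenol; 32 E–F–G trimer phenol
Product: 34 heptadecabenzyl heptamer aldehyde (ring D is a 2-(benzyloxy)benzaldehyde bearing the A–B–C aryloxy group at C4 para to CHO plus the E–F–G aryloxy group at C6 ortho to CHO), via tetramer fluoroaldehyde 33 (not isolated)
Conditions: 18 (1.0 equiv), 3 (1.0 equiv), Cs2CO3, NMP, 50 °C, argon, until 18 is consumed (19F NMR control); then 32 (1.05 equiv), Cs2CO3, 110 °C
Reagents that add atoms: none
Why: Each substitution is an addition–elimination (SNAr): the cesium phenoxide adds to a C–F carbon of ring D, the charge of the Meisenheimer anion spreads onto the formyl oxygen, and fluoride leaves. The closest known reaction type is the stepwise displacement of first the 4-fluorine and then the 2-fluorine of 2,4-difluorobenzaldehydes by phenoxides. No ring closes and no stereocentre is formed; the two new bonds are C1 of ring D to the ring C oxygen and C5 of ring D to the ring E oxygen. The step needs site selectivity between the two fluorines, and three things secure it: the para fluorine lies between two hydrogens whereas the ortho fluorine lies beside the formyl group, the phenoxide of 18 is flanked by an aryloxy and a benzyloxy group and can hardly reach the ortho carbon, and in NMP the solvated cesium ion offers no chelation to the carbonyl oxygen that could steer attack to the ortho carbon. Once the first aryloxy group is on, 33 is less electrophilic and should persist at 50 °C, and 32, which has a hydrogen on one side of its phenoxide oxygen, is added only when 18 is used up and then needs 110 °C. Step 5 runs the same first displacement on the same aldehyde with a small, equally hindered phenoxide and so tests the selectivity beforehand.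

Step 23
Reactants: 34 heptadecabenzyl heptamer aldehyde
Product: 36 heptadecabenzyl heptamer phenol (free hydroxyl at C4 of ring D), via heptamer formate 35 (not isolated)
Conditions: mCPBA, CH2Cl2, 0 °C → rt; then cat. K2CO3, MeOH–THF, rt
Reagents that add atoms: mCPBA, O=C(OO)c1cccc(Cl)c1
Why: Baeyer–Villiger form of the Dakin oxidation followed by formate methanolysis: the migrating ring D carbon carries oxygen substituents at both ortho positions and at the para position, which should make the formyl group by far the most peracid-reactive site of the heptamer and place the missing hydroxyl at C4 of ring D.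

Step 24
Reactants: 36 heptadecabenzyl heptamer phenol
Product: 37 CNP0130704.0 (target)
Conditions: H2 (1 atm), 10% Pd/C, THF–MeOH, rt; filtration and concentration under argon
Reagents that add atoms: none
Why: Catalytic hydrogenolysis of benzyl aryl ethers: all seventeen O–CH2Ph bonds are cleaved under neutral conditions that do not touch diaryl ethers, toluene is the only by-product, and work-up under argon protects the pyrogallol-type rings from air.

Compound list
1 | 3,5-difluorophenol | Oc1cc(F)cc(F)c1 | starting material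
2 | 2,4-difluoro-6-hydroxybenzaldehyde | O=Cc1c(O)cc(F)cc1F | intermediate
3 | 2-(benzyloxy)-4,6-difluorobenzaldehyde (ring D linchpin, also source of ring B) | O=Cc1c(F)cc(F)cc1OCc9ccccc9 | intermediate
4 | 2,4,6-trihydroxybenzaldehyde | O=Cc1c(O)cc(O)cc1O | starting material
5 | 2,4,6-tris(benzyloxy)benzaldehyde | O=Cc1c(OCc9ccccc9)cc(OCc9ccccc9)cc1OCc9ccccc9 | intermediate
6 | 2,4,6-tris(benzyloxy)phenyl formate (ring A formate) | O=COc1c(OCc9ccccc9)cc(OCc9ccccc9)cc1OCc9ccccc9 | intermediate
7 | 2,4,6-tris(benzyloxy)phenol (ring A phenol) | Oc1c(OCc9ccccc9)cc(OCc9ccccc9)cc1OCc9ccccc9 | intermediate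
8 | 2-(benzyloxy)-6-fluoro-4-[2,4,6-tris(benzyloxy)phenoxy]benzaldehyde | O=Cc1c(F)cc(Oc2c(OCc9ccccc9)cc(OCc9ccccc9)cc2OCc9ccccc9)cc1OCc9ccccc9 | intermediate
9 | 2,6-bis(benzyloxy)-4-[2,4,6-tris(benzyloxy)phenoxy]benzaldehyde | O=Cc1c(OCc9ccccc9)cc(Oc2c(OCc9ccccc9)cc(OCc9ccccc9)cc2OCc9ccccc9)cc1OCc9ccccc9 | intermediate
10 | 2,6-bis(benzyloxy)-4-[2,4,6-tris(benzyloxy)phenoxy]phenyl formate (A–B formate) | O=COc1c(OCc9ccccc9)cc(Oc2c(OCc9ccccc9)cc(OCc9ccccc9)cc2OCc9ccccc9)cc1OCc9ccccc9 | intermediate
11 | 2,6-bis(benzyloxy)-4-[2,4,6-tris(benzyloxy)phenoxy]phenol (A–B phenol) | Oc1c(OCc9ccccc9)cc(Oc2c(OCc9ccccc9)cc(OCc9ccccc9)cc2OCc9ccccc9)cc1OCc9ccccc9 | intermediate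
12 | 5-bromo-1,2,3-trimethoxybenzene | COc1cc(Br)cc(OC)c1OC | starting material
13 | 6-bromo-2,3,4-trimethoxybenzaldehyde | O=Cc1c(Br)cc(OC)c(OC)c1OC | intermediate
14 | 6-bromo-2,3,4-trihydroxybenzaldehyde | O=Cc1c(Br)cc(O)c(O)c1O | intermediate
15 | 2,3,4-tris(benzyloxy)-6-bromobenzaldehyde (ring C bromoaldehyde) | O=Cc1c(Br)cc(OCc9ccccc9)c(OCc9ccccc9)c1OCc9ccccc9 | intermediate
16 | 2,3,4-tris(benzyloxy)-6-{2,6-bis(benzyloxy)-4-[2,4,6-tris(benzyloxy)phenoxy]phenoxy}benzaldehyde (A–B–C aldehyde) | c9ccccc9COc1cc(OCc9ccccc9)c(Oc2cc(OCc9ccccc9)c(Oc3cc(OCc9ccccc9)c(OCc9ccccc9)c(OCc9ccccc9)c3C=O)c(OCc9ccccc9)c2)c(OCc9ccccc9)c1 | intermediate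
17 | A–B–C formate (formate ester of 18) | c9ccccc9COc1cc(OCc9ccccc9)c(Oc2cc(OCc9ccccc9)c(Oc3cc(OCc9ccccc9)c(OCc9ccccc9)c(OCc9ccccc9)c3OC=O)c(OCc9ccccc9)c2)c(OCc9ccccc9)c1 | intermediate
18 | A–B–C trimer phenol, 2,3,4-tris(benzyloxy)-6-{2,6-bis(benzyloxy)-4-[2,4,6-tris(benzyloxy)phenoxy]phenoxy}phenol; free hydroxyl on ring C between the ring B ether and a benzyloxy group | c9ccccc9COc1cc(OCc9ccccc9)c(Oc2cc(OCc9ccccc9)c(Oc3cc(OCc9ccccc9)c(OCc9ccccc9)c(OCc9ccccc9)c3O)c(OCc9ccccc9)c2)c(OCc9ccccc9)c1 | intermediate
19 | 3,4,5-trihydroxybenzaldehyde | O=Cc1cc(O)c(O)c(O)c1 | starting material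
20 | 3,4,5-tris(benzyloxy)benzaldehyde | O=Cc1cc(OCc9ccccc9)c(OCc9ccccc9)c(OCc9ccccc9)c1 | intermediate
21 | 3,4,5-tris(benzyloxy)phenyl formate (ring G formate) | O=COc1cc(OCc9ccccc9)c(OCc9ccccc9)c(OCc9ccccc9)c1 | intermediate
22 | 3,4,5-tris(benzyloxy)phenol (ring G phenol) | Oc1cc(OCc9ccccc9)c(OCc9ccccc9)c(OCc9ccccc9)c1 | intermediate
23 | 3,4,5-tris(benzyloxy)-2-bromobenzaldehyde (ring E bromoaldehyde) | O=Cc1cc(OCc9ccccc9)c(OCc9ccccc9)c(OCc9ccccc9)c1Br | intermediate
24 | 4-bromo-3,5-dimethoxybenzaldehyde | COc1cc(C=O)cc(OC)c1Br | starting material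
25 | 4-bromo-3,5-dihydroxybenzaldehyde | O=Cc1cc(O)c(Br)c(O)c1 | intermediate
26 | 3,5-bis(benzyloxy)-4-bromobenzaldehyde (ring F bromoaldehyde) | O=Cc1cc(OCc9ccccc9)c(Br)c(OCc9ccccc9)c1 | intermediate
27 | 3,5-bis(benzyloxy)-4-[3,4,5-tris(benzyloxy)phenoxy]benzaldehyde | O=Cc1cc(OCc9ccccc9)c(Oc2cc(OCc9ccccc9)c(OCc9ccccc9)c(OCc9ccccc9)c2)c(OCc9ccccc9)c1 | intermediate
28 | 3,5-bis(benzyloxy)-4-[3,4,5-tris(benzyloxy)phenoxy]phenyl formate (F–G formate) | O=COc1cc(OCc9ccccc9)c(Oc2cc(OCc9ccccc9)c(OCc9ccccc9)c(OCc9ccccc9)c2)c(OCc9ccccc9)c1 | intermediate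
29 | 3,5-bis(benzyloxy)-4-[3,4,5-tris(benzyloxy)phenoxy]phenol (F–G phenol) | Oc1cc(OCc9ccccc9)c(Oc2cc(OCc9ccccc9)c(OCc9ccccc9)c(OCc9ccccc9)c2)c(OCc9ccccc9)c1 | intermediate
30 | 3,4,5-tris(benzyloxy)-2-{3,5-bis(benzyloxy)-4-[3,4,5-tris(benzyloxy)phenoxy]phenoxy}benzaldehyde (E–F–G aldehyde) | O=Cc1cc(OCc9ccccc9)c(OCc9ccccc9)c(OCc9ccccc9)c1Oc2cc(OCc9ccccc9)c(Oc3cc(OCc9ccccc9)c(OCc9ccccc9)c(OCc9ccccc9)c3)c(OCc9ccccc9)c2 | intermediate
31 | E–F–G formate (formate ester of 32) | O=COc1cc(OCc9ccccc9)c(OCc9ccccc9)c(OCc9ccccc9)c1Oc2cc(OCc9ccccc9)c(Oc3cc(OCc9ccccc9)c(OCc9ccccc9)c(OCc9ccccc9)c3)c(OCc9ccccc9)c2 | intermediate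
32 | E–F–G trimer phenol, 3,4,5-tris(benzyloxy)-2-{3,5-bis(benzyloxy)-4-[3,4,5-tris(benzyloxy)phenoxy]phenoxy}phenol; free hydroxyl on ring E | Oc1cc(OCc9ccccc9)c(OCc9ccccc9)c(OCc9ccccc9)c1Oc2cc(OCc9ccccc9)c(Oc3cc(OCc9ccccc9)c(OCc9ccccc9)c(OCc9ccccc9)c3)c(OCc9ccccc9)c2 | intermediate
33 | tetramer fluoroaldehyde: 2-(benzyloxy)-6-fluorobenzaldehyde whose C4, para to CHO, bears the ring C oxygen of the A–B–C trimer | c9ccccc9COc1cc(OCc9ccccc9)c(Oc2cc(OCc9ccccc9)c(Oc3cc(OCc9ccccc9)c(OCc9ccccc9)c(OCc9ccccc9)c3Oc3cc(OCc9ccccc9)c(C=O)c(F)c3)c(OCc9ccccc9)c2)c(OCc9ccccc9)c1 | intermediate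
34 | heptadecabenzyl heptamer aldehyde (formyl group at C4 of ring D) | c9ccccc9COc1cc(OCc9ccccc9)c(Oc2cc(OCc9ccccc9)c(Oc3cc(OCc9ccccc9)c(OCc9ccccc9)c(OCc9ccccc9)c3Oc3cc(OCc9ccccc9)c(C=O)c(Oc4cc(OCc9ccccc9)c(OCc9ccccc9)c(OCc9ccccc9)c4Oc4cc(OCc9ccccc9)c(Oc5cc(OCc9ccccc9)c(OCc9ccccc9)c(OCc9ccccc9)c5)c(OCc9ccccc9)c4)c3)c(OCc9ccccc9)c2)c(OCc9ccccc9)c1 | intermediate
35 | heptamer formate (formyloxy group at C4 of ring D) | c9ccccc9COc1cc(OCc9ccccc9)c(Oc2cc(OCc9ccccc9)c(Oc3cc(OCc9ccccc9)c(OCc9ccccc9)c(OCc9ccccc9)c3Oc3cc(OCc9ccccc9)c(OC=O)c(Oc4cc(OCc9ccccc9)c(OCc9ccccc9)c(OCc9ccccc9)c4Oc4cc(OCc9ccccc9)c(Oc5cc(OCc9ccccc9)c(OCc9ccccc9)c(OCc9ccccc9)c5)c(OCc9ccccc9)c4)c3)c(OCc9ccccc9)c2)c(OCc9ccccc9)c1 | intermediate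
36 | heptadecabenzyl heptamer phenol (free hydroxyl at C4 of ring D) | c9ccccc9COc1cc(OCc9ccccc9)c(Oc2cc(OCc9ccccc9)c(Oc3cc(OCc9ccccc9)c(OCc9ccccc9)c(OCc9ccccc9)c3Oc3cc(OCc9ccccc9)c(O)c(Oc4cc(OCc9ccccc9)c(OCc9ccccc9)c(OCc9ccccc9)c4Oc4cc(OCc9ccccc9)c(Oc5cc(OCc9ccccc9)c(OCc9ccccc9)c(OCc9ccccc9)c5)c(OCc9ccccc9)c4)c3)c(OCc9ccccc9)c2)c(OCc9ccccc9)c1 | intermediate
37 | CNP0130704.0, heptameric phlorotannin with eighteen free hydroxyls (achiral) | Oc1cc(O)c(Oc2cc(O)c(Oc3cc(O)c(O)c(O)c3Oc3cc(O)c(O)c(Oc4cc(O)c(O)c(O)c4Oc4cc(O)c(Oc5cc(O)c(O)c(O)c5)c(O)c4)c3)c(O)c2)c(O)c1 | target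

Total step count: 24.
Longest linear sequence: 10 steps (3, 4, 5, 6, 7, 11, 12, 22, 23, 24).

Steps most likely to fail

Step 22. Three things may go wrong:
- The first displacement may lose its site selectivity, with attack beside the formyl group.
- The second displacement may stall at the crowded ortho carbon.
- At 110 °C the aryloxy group already sitting para to the formyl group may be exchanged by the second phenoxide.

The fallback uses two leaving groups of different kind, so that one bond is made by SNAr and the other by copper catalysis. It sets out from 32 and comes back to the route at 34.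
- Purchased 4-bromo-2,6-difluorobenzaldehyde F1 is treated with one equivalent of BnOH and NaH in THF at 0 °C. This should replace one of the two equivalent ortho fluorines and give 2-(benzyloxy)-4-bromo-6-fluorobenzaldehyde F2.
- Phenol 32 with Cs2CO3 in NMP at 90 °C can then displace only fluoride, because bromide is a much poorer leaving group in addition–elimination. This gives the E–F–G bromoaldehyde F3.
- The bromine of F3, para to the formyl group and between two hydrogens, is finally coupled with the hindered phenol 18 (CuI, picolinic acid, K3PO4, DMSO, 95 °C, Ullmann type) to give 34.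

Step 11. C–O bond formation between a di-ortho-substituted phenoxide and an electron-rich bromide may be so slow that reduction of the C–Br bond or copper-mediated oxidation of the electron-rich phenol takes over. The fallback drops the metal and uses addition–elimination at a C–F bond, where the small leaving group and the out-of-plane approach of the nucleophile suffer less from crowding. It sets out from 15 and comes back at 16.
- Aldehyde 15 is protected with ethylene glycol (TsOH, toluene, water separator) as 2-[2,3,4-tris(benzyloxy)-6-bromophenyl]-1,3-dioxolane F4.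
- Bromine–lithium exchange with n-BuLi in THF at −78 °C gives the ring C aryllithium F5.
- F5 is quenched at once with N-fluorobenzenesulfonimide to give 2-[2,3,4-tris(benzyloxy)-6-fluorophenyl]-1,3-dioxolane F6.
- Aqueous HCl in THF frees 2,3,4-tris(benzyloxy)-6-fluorobenzaldehyde F7.
- F7 is heated with 11 and Cs2CO3 in NMP at 130 °C to give 16.

Step 18. The two benzyloxy groups beside the bromine may block the copper catalyst, so that protodebromination of 26 and slow decay of the aldehyde win over coupling. The fallback is again uncatalysed SNAr at a fluoride, here para to the formyl group. It sets out from 26 and comes back at 27.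
- Aldehyde 26 is converted with ethylene glycol and TsOH into 2-[3,5-bis(benzyloxy)-4-bromophenyl]-1,3-dioxolane F8.
- n-BuLi in THF at −78 °C gives the ring F aryllithium F9.
- N-fluorobenzenesulfonimide turns F9 into 2-[3,5-bis(benzyloxy)-4-fluorophenyl]-1,3-dioxolane F10.
- Aqueous HCl in THF gives 3,5-bis(benzyloxy)-4-fluorobenzaldehyde F11.
- The unhindered phenoxide of 22 (Cs2CO3, NMP, 130 °C) displaces the fluoride of F11 to give 27.

Further compounds
F1 | step 22 | 4-bromo-2,6-difluorobenzaldehyde (purchased) | O=Cc1c(F)cc(Br)cc1F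
F2 | step 22 | 2-(benzyloxy)-4-bromo-6-fluorobenzaldehyde | O=Cc1c(F)cc(Br)cc1OCc9ccccc9
F3 | step 22 | E–F–G bromoaldehyde: 2-(benzyloxy)-4-bromobenzaldehyde bearing at C6 the ring E oxygen of 32 | O=Cc1c(Oc2cc(OCc9ccccc9)c(OCc9ccccc9)c(OCc9ccccc9)c2Oc3cc(OCc9ccccc9)c(Oc4cc(OCc9ccccc9)c(OCc9ccccc9)c(OCc9ccccc9)c4)c(OCc9ccccc9)c3)cc(Br)cc1OCc9ccccc9
F4 | step 11 | 2-[2,3,4-tris(benzyloxy)-6-bromophenyl]-1,3-dioxolane | Brc1cc(OCc9ccccc9)c(OCc9ccccc9)c(OCc9ccccc9)c1C2OCCO2
F5 | step 11 | ring C aryllithium, [3,4,5-tris(benzyloxy)-2-(1,3-dioxolan-2-yl)phenyl]lithium | [Li]c1cc(OCc9ccccc9)c(OCc9ccccc9)c(OCc9ccccc9)c1C2OCCO2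
F6 | step 11 | 2-[2,3,4-tris(benzyloxy)-6-fluorophenyl]-1,3-dioxolane | Fc1cc(OCc9ccccc9)c(OCc9ccccc9)c(OCc9ccccc9)c1C2OCCO2
F7 | step 11 | 2,3,4-tris(benzyloxy)-6-fluorobenzaldehyde | O=Cc1c(F)cc(OCc9ccccc9)c(OCc9ccccc9)c1OCc9ccccc9
F8 | step 18 | 2-[3,5-bis(benzyloxy)-4-bromophenyl]-1,3-dioxolane | Brc1c(OCc9ccccc9)cc(C2OCCO2)cc1OCc9ccccc9
F9 | step 18 | ring F aryllithium, [2,6-bis(benzyloxy)-4-(1,3-dioxolan-2-yl)phenyl]lithium | [Li]c1c(OCc9ccccc9)cc(C2OCCO2)cc1OCc9ccccc9
F10 | step 18 | 2-[3,5-bis(benzyloxy)-4-fluorophenyl]-1,3-dioxolane | Fc1c(OCc9ccccc9)cc(C2OCCO2)cc1OCc9ccccc9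
F11 | step 18 | 3,5-bis(benzyloxy)-4-fluorobenzaldehyde | O=Cc1cc(OCc9ccccc9)c(F)c(OCc9ccccc9)c1
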